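The numbers in the tables are simulated on assumed constants, and the scatter is random.

In a one-step world whose rate follows [substrate], Sunday's and Thursday's runs, which differ in the substrate charge, show the same percent of target at the same time.

| flask | substrate | partner | catalyst | remark | time |
|---|---|---|---|---|---|
| Sunday's | 0.073 M | 0.131 M | 0.88 mM | run made earlier |  |
| Friday's | 0.073 M | 0.131 M | 1.2 mM | run made earlier |  |
| Saturday's | 0.073 M | 0.131 M | 1.9 mM | run made earlier |  |
| Thursday's | 0.11 M | 0.131 M | 0.88 mM | run made earlier |  |
| blue | 0.073 M | 0.131 M | 0.88 mM | everything together at the start | 3.0 d |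
| violet | 0.073 M | 0.131 M (fed, over 30 h) | 0.88 mM | all else is in the flask from the start; the feed brings no volume worth counting | 3.0 d |
| grey | 0.073 M (fed, over 30 h) | 0.131 M | 0.88 mM | all else is in the flask from the start; the feed brings no volume worth counting | 3.0 d |

| run | time / d | target / % | substrate / % |
|---|---|---|---|
| Sunday's | 0.250 | 13 | 89 |
| Sunday's | 0.417 | 16 | 85 |
| Sunday's | 0.625 | 22 | 78 |
| Sunday's | 1.04 | 31 | 69 |
| Sunday's | 1.67 | 43 | 54 |
| Sunday's | 3.00 | 67 | 33 |
| Friday's | 0.417 | 24 | 77 |
| Friday's | 0.833 | 36 | 64 |
| Friday's | 1.25 | 49 | 54 |
| Friday's | 1.67 | 55 | 41 |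
| Friday's | 2.08 | 68 | 33 |
| Friday's | 2.50 | 77 | 23 |
| Saturday's | 0.417 | 36 | 63 |
| Saturday's | 0.833 | 53 | 46 |
| Saturday's | 1.25 | 70 | 32 |
| Saturday's | 1.67 | 82 | 20 |
| Saturday's | 2.08 | 91 | 9 |
| Saturday's | 2.50 | 97 | 2 |
| Thursday's | 0.208 | 9 | 94 |
| Thursday's | 0.333 | 9 | 89 |
| Thursday's | 0.625 | 17 | 85 |
| Thursday's | 1.25 | 24 | 73 |
| Thursday's | 2.50 | 41 | 63 |

(scatter of a reading: 1.5 percentage points)

- the flask that comes out highest in amount of target, in percent of the substrate charged, or "all alike" when all lie within 1.5 percentage points (blue / violet / grey / all alike)
- target at the end, in percent of the substrate charged, blue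
- target at the end, in percent of the substrate charged, violet
- target at the end, in percent of the substrate charged, grey



At 0.625 d they read 22% and 17%, so percent is the wrong scale. Count turnovers instead, starting from the last reading of Sunday's run:

count = [target] / [catalyst] = 67% × 0.073 M / 0.88 mM = 55.6

This turnover count, the target made per catalyst charged, reads 18.2 for Sunday's run and 21.2 for Thursday's at 0.625 d, and one Thursday reading scatters by 1.88. At 0.417 d, Sunday's run counts 13.3 and Saturday's, with 1.9 mM of catalyst, 13.8. So at this partner charge the count follows the clock, not the substrate charge: the reaction reads as zero order in substrate.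

My reckoning follows. Blue repeats Sunday's recipe, so I put its count at 55.6 of the 83.0 its charge allows. In grey the feed supplies 66.4 d⁻¹ in turnovers, more than the early pace of 31.8 d⁻¹ read from Sunday's run, so I give grey blue's count. The count was read in runs with all the partner charged at the start, so it gives no figure for violet, and there I expect a lower count without naming one.

The forecast names blue highest, with blue at 67% (64.5% to 69%), violet at 55% (49% to 60%) and grey at 66% (61% to 69%), holding that “the rate is about zero order in substrate”. Its grey comes to a count of 54.8, a little below the 55.6 I gave grey.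

The flasks end at 67.9% for blue, 57.7% for violet and 65.3% for grey, with blue highest. A partner charge of 0.121 M or 0.141 M, all else held, moves blue by 5 points, out of the forecast's range for blue.

    substrate + partner + catalyst → target + catalyst, rate k1*[substrate]*[partner]*[catalyst]/(1 + ([substrate]/sat1)) (1.14 mM, k = 231 L² mol⁻² min⁻¹)
    partner ⇌ dormant form (K = 1.20, k = 0.00128 min⁻¹)

Violet counts 47.9, fewer than the 55.6 read from Sunday's run. The gap of 10 percentage points between blue and violet needs two things together, the [substrate] term below the line and the way back from dormant form to partner: the run without the term shows 0 points, the run without the way back 0.17 points. The neighbour flask, violet with 0.12 M of substrate, ends at a lower 35.4%, yet its count is 48.3.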